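**Retrosynthetic overview**
1. Target 16 ← hydroxy enone 13 by acetylation of the tertiary hydroxyl and conversion of CH2OSi into CO2H. Ring numbering used below: C1 carbonyl, C2=C3, C4 oxygen-bearing quaternary carbon, C5 the CH that carries the pentenyl group.
2. Enabling feature: in the only ring, C1 and C4 stand 1,4 to each other across the cis C2=C3 bond, and C5 carries one H and one carbon chain. C1–C4 plus one oxygen are therefore a 2,5-disubstituted furan in disguise, with C5 as a carbinol carbon on its side chain.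
3. Key disconnection: the C4–C5 ring bond (quaternary carbon to CH) → furyl carbinol 9 and water, by an enantioselective Piancatelli rearrangement. The furan ring, which is not in the target, is opened as the cyclopentenone, the only ring of the skeleton, is closed; C5 is then corrected by epimerization.
4. 9 ← 5-lithiated 2-alkylfuran 5 + (Z)-hex-3-enal 7; 5 ← furan 3 + C8 bromide 2.

Key step: step 5

Which enantiomer of the acid delivers the (4S) product is assigned by a test reaction.

**Step 1**
Reactants: 1 8-bromooctan-1-ol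
Product: 2 (8-bromooctyloxy)(tert-butyl)diphenylsilane
Conditions: TBDPSCl, imidazole, CH2Cl2, 0 °C → rt
Reagents that add atoms: tert-butyl(chloro)diphenylsilane (TBDPSCl), CC(C)(C)[Si](Cl)(c1ccccc1)c1ccccc1
Why: Standard silylation of a primary alcohol; the TBDPS ether is chosen because it should survive organolithium reagents and the aqueous acid of steps 5 and 6.

**Step 2**
Reactants: 3 furan; 2 (8-bromooctyloxy)(tert-butyl)diphenylsilane
Product: 5 tert-butyl{[8-(furan-2-yl)octyl]oxy}diphenylsilane, via 2-furyllithium 4 (not isolated)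
Conditions: 3 (3 equiv), n-BuLi, THF, −78 → 0 °C; then 2, DMPU, 0 °C → rt
Reagents that add atoms: none
Why: α-Lithiation of furan followed by SN2 alkylation with a primary bromide is well precedented; excess furan should suppress 2,5-dialkylation.

**Step 3**
Reactants: 6 (Z)-hex-3-en-1-ol
Product: 7 (Z)-hex-3-enal
Conditions: Dess–Martin periodinane (1,1,1-triacetoxy-1,1-dihydro-1,2-benziodoxol-3(1H)-one), NaHCO3, CH2Cl2, 0 °C → rt; used at once as a solution
Reagents that add atoms: none
Why: Buffered Dess–Martin oxidation should give the β,γ-unsaturated aldehyde without migration or isomerization of the cis double bond.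

**Step 4**
Reactants: 5 tert-butyl{[8-(furan-2-yl)octyl]oxy}diphenylsilane; 7 (Z)-hex-3-enal
Product: 9 (3Z)-1-(5-{8-[(tert-butyldiphenylsilyl)oxy]octyl}furan-2-yl)hex-3-en-1-ol (racemic at the carbinol carbon), via 5-lithiofuran 8 (not isolated)
Conditions: n-BuLi, TMEDA, THF, 0 °C; then 7, −78 °C; then H2O
Reagents that add atoms: none
Why: Lithiation of a 2-alkylfuran at the free α-position and 1,2-addition to an aldehyde at low temperature; the carbinol centre is made racemic on purpose because it becomes planar in step 5.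

**Step 5**
Reactants: 9 (3Z)-1-(5-{8-[(tert-butyldiphenylsilyl)oxy]octyl}furan-2-yl)hex-3-en-1-ol
Product: 12 (4S,5R)-4-{8-[(tert-butyldiphenylsilyl)oxy]octyl}-4-hydroxy-5-[(2Z)-pent-2-en-1-yl]cyclopent-2-en-1-one, via dihydrofuran hemiketal 10 (not isolated), via dihydroxypentadienyl cation 11 (not isolated)
Conditions: 3,3'-bis(2,4,6-triisopropylphenyl)-1,1'-binaphthyl-2,2'-diyl N-triflylphosphoramide (10 mol%, of the handedness that gives 4S), H2O (20 equiv), toluene, 40 °C
Reagents that add atoms: water, O
Why: Proposed new method: the chiral acid ionizes the furyl carbinol, water adds to the alkyl-bearing furan carbon to give hemiketal 10, and ring opening delivers the 1,4-dihydroxypentadienyl cation 11, which is held by the chiral phosphoramidate through two O–H···O hydrogen bonds and closes by thermal conrotatory 4π electrocyclization between its two termini before tautomerizing to the enone. The closest known reactions are the racemic Piancatelli rearrangement of 5-alkyl-2-furyl alkyl carbinols in water (ZnCl2 or Dy(OTf)3) and the chiral phosphoric acid-catalyzed enantioselective aza-Piancatelli rearrangement with anilines; what is new is water as the nucleophile under chiral Brønsted acid control. The five-membered ring is closed by 4π conrotatory (Nazarov-type) electrocyclization, which forms the bond between the oxygen-bearing quaternary carbon C4 and C5. C4 is set by the sense of conrotation, which the chiral counteranion dictates, and C5 follows from C4 because the out,out cation is expected to close with the new hydroxyl trans to the pentenyl group, hence (4S,5R). The step needs water to attack the substituted furan carbon (attack at the carbinol carbon only regenerates 9) and must avoid proton loss from the cation to a dienylfuran and later drift of the product to the 2,3-dialkyl-4-hydroxy isomer; the donor alkyl group on the furan, the excess of water and the mild temperature should secure this, while the cis geometry of C2=C3 needed for closure is fixed by the furan ring.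

**Step 6**
Reactants: 12 (4S,5R)-4-{8-[(tert-butyldiphenylsilyl)oxy]octyl}-4-hydroxy-5-[(2Z)-pent-2-en-1-yl]cyclopent-2-en-1-one
Product: 13 (4S,5S)-4-{8-[(tert-butyldiphenylsilyl)oxy]octyl}-4-hydroxy-5-[(2Z)-pent-2-en-1-yl]cyclopent-2-en-1-one
Conditions: p-toluenesulfonic acid monohydrate (10 mol%), CHCl3, 40 °C; chromatography, recovered 12 resubmitted
Reagents that add atoms: none
Why: Acid-catalyzed enolization toward C5 (α-epimerization of a ketone) should equilibrate 12 to the more stable epimer 13, in which the pentenyl group is trans to the larger octyl chain and cis to the small hydroxyl; C4 is untouched, and any 13 already formed in step 5 is simply carried through.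

**Step 7**
Reactants: 13 (4S,5S)-4-{8-[(tert-butyldiphenylsilyl)oxy]octyl}-4-hydroxy-5-[(2Z)-pent-2-en-1-yl]cyclopent-2-en-1-one
Product: 14 (1S,5S)-1-{8-[(tert-butyldiphenylsilyl)oxy]octyl}-4-oxo-5-[(2Z)-pent-2-en-1-yl]cyclopent-2-en-1-yl acetate
Conditions: Ac2O, 4-(dimethylamino)pyridine (DMAP), pyridine, rt → 40 °C
Reagents that add atoms: acetic anhydride, CC(=O)OC(C)=O
Why: Nucleophile-catalyzed acylation of a tertiary alcohol; the weak base pyridine should not trigger loss of acetate from the β-acetoxy ketone, and C5 is already in its preferred configuration.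

**Step 8**
Reactants: 14 (1S,5S)-1-{8-[(tert-butyldiphenylsilyl)oxy]octyl}-4-oxo-5-[(2Z)-pent-2-en-1-yl]cyclopent-2-en-1-yl acetate
Product: 15 (1S,5S)-1-(8-hydroxyoctyl)-4-oxo-5-[(2Z)-pent-2-en-1-yl]cyclopent-2-en-1-yl acetate
Conditions: HF·pyridine, THF/pyridine, 0 °C → rt
Reagents that add atoms: none
Why: Fluoride-mediated desilylation under buffered, non-basic conditions should leave the tertiary acetate, the enone and the C5 centre untouched.

**Step 9**
Reactants: 15 (1S,5S)-1-(8-hydroxyoctyl)-4-oxo-5-[(2Z)-pent-2-en-1-yl]cyclopent-2-en-1-yl acetate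
Product: 16 8-{(1S,5S)-1-acetoxy-4-oxo-5-[(2Z)-pent-2-en-1-yl]cyclopent-2-en-1-yl}octanoic acid
Conditions: 2,2,6,6-tetramethylpiperidin-1-oxyl (TEMPO, 20 mol%), PhI(OAc)2, MeCN/H2O, rt
Reagents that add atoms: water, O
Why: Oxoammonium-mediated oxidation of the primary alcohol through the aldehyde hydrate to the carboxylic acid; the mildly acidic medium should spare the cis alkene, the enone, the tertiary acetate and the C5 configuration.

**Compound list**
1 | 8-bromooctan-1-ol | OCCCCCCCCBr | starting material
2 | (8-bromooctyloxy)(tert-butyl)diphenylsilane | BrCCCCCCCCO[Si](c1ccccc1)(c1ccccc1)C(C)(C)C | intermediate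
3 | furan | c1ccoc1 | starting material
4 | 2-furyllithium | [Li]c1ccco1 | intermediate
5 | tert-butyl{[8-(furan-2-yl)octyl]oxy}diphenylsilane | c1coc(CCCCCCCCO[Si](c2ccccc2)(c2ccccc2)C(C)(C)C)c1 | intermediate
6 | (Z)-hex-3-en-1-ol | CC/C=C\CCO | starting material
7 | (Z)-hex-3-enal | CC/C=C\CC=O | intermediate
8 | tert-butyl{[8-(5-lithiofuran-2-yl)octyl]oxy}diphenylsilane | [Li]c1ccc(CCCCCCCCO[Si](c2ccccc2)(c2ccccc2)C(C)(C)C)o1 | intermediate
9 | (3Z)-1-(5-{8-[(tert-butyldiphenylsilyl)oxy]octyl}furan-2-yl)hex-3-en-1-ol, racemic at the carbinol carbon | CC/C=C\CC(O)c1ccc(CCCCCCCCO[Si](c2ccccc2)(c2ccccc2)C(C)(C)C)o1 | intermediate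
10 | 2-{8-[(tert-butyldiphenylsilyl)oxy]octyl}-5-[(3Z)-hex-3-en-1-ylidene]-2,5-dihydrofuran-2-ol, side chain on the ring-oxygen side of the exocyclic double bond | CC/C=C\C/C=C1/C=CC(O)(CCCCCCCCO[Si](c2ccccc2)(c2ccccc2)C(C)(C)C)O1 | intermediate
11 | O-protonated (10Z,12Z,15Z)-1-[(tert-butyldiphenylsilyl)oxy]-12-hydroxyoctadeca-10,12,15-trien-9-one (1,4-dihydroxypentadienyl cation) | CC/C=C\C/C=C(O)/C=C\C(=[OH+])CCCCCCCCO[Si](c1ccccc1)(c1ccccc1)C(C)(C)C | intermediate
12 | (4S,5R)-4-{8-[(tert-butyldiphenylsilyl)oxy]octyl}-4-hydroxy-5-[(2Z)-pent-2-en-1-yl]cyclopent-2-en-1-one | CC/C=C\C[C@H]1C(=O)C=C[C@]1(CCCCCCCCO[Si](c2ccccc2)(c2ccccc2)C(C)(C)C)O | intermediate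
13 | (4S,5S)-4-{8-[(tert-butyldiphenylsilyl)oxy]octyl}-4-hydroxy-5-[(2Z)-pent-2-en-1-yl]cyclopent-2-en-1-one | CC/C=C\C[C@@H]1C(=O)C=C[C@]1(CCCCCCCCO[Si](c2ccccc2)(c2ccccc2)C(C)(C)C)O | intermediate
14 | (1S,5S)-1-{8-[(tert-butyldiphenylsilyl)oxy]octyl}-4-oxo-5-[(2Z)-pent-2-en-1-yl]cyclopent-2-en-1-yl acetate | CC/C=C\C[C@@H]1C(=O)C=C[C@]1(CCCCCCCCO[Si](c2ccccc2)(c2ccccc2)C(C)(C)C)OC(C)=O | intermediate
15 | (1S,5S)-1-(8-hydroxyoctyl)-4-oxo-5-[(2Z)-pent-2-en-1-yl]cyclopent-2-en-1-yl acetate | CC/C=C\C[C@@H]1C(=O)C=C[C@]1(CCCCCCCCO)OC(C)=O | intermediate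
16 | 8-{(1S,5S)-1-acetoxy-4-oxo-5-[(2Z)-pent-2-en-1-yl]cyclopent-2-en-1-yl}octanoic acid | CC/C=C\C[C@@H]1C(=O)C=C[C@]1(CCCCCCCC(=O)O)OC(C)=O | target

**Totals**
Total step count: 9. Longest linear sequence: 8 steps (steps 1, 2, 4, 5, 6, 7, 8, 9); step 3 is a one-step side branch.

**Steps most likely to fail**

Step 5 (Proposed new method). The conrotatory closure may proceed with poor enantiofacial discrimination, or the furfuryl cation may lose a proton to a dienylfuran when little water is present. The fallback sets out from 9 and returns at 13. ZnCl2 in 1,4-dioxane/water at reflux (or Dy(OTf)3 in t-BuOH/water at 80 °C), the classical Piancatelli conditions, should convert 9 into racemic trans-hydroxy enone. This is 12 together with its enantiomer (4R,5S)-4-{8-[(tert-butyldiphenylsilyl)oxy]octyl}-4-hydroxy-5-[(2Z)-pent-2-en-1-yl]cyclopent-2-en-1-one F1. The equilibration of step 6 applied to this racemate should give 13 together with its enantiomer (4R,5R)-4-{8-[(tert-butyldiphenylsilyl)oxy]octyl}-4-hydroxy-5-[(2Z)-pent-2-en-1-yl]cyclopent-2-en-1-one F2. Preparative chromatography on a chiral stationary phase (amylose tris(3,5-dimethylphenylcarbamate)) then supplies 13, and the route continues with step 7.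

Step 6. Enolization toward C5 may be slow relative to acid-promoted loss of the tertiary hydroxyl or ring-opening by retro-aldol cleavage, which would erode C4. The fallback sets out from 12 and returns at 14. Acetylation of 12 under the conditions of step 7 gives the C5-epimeric acetate (1S,5R)-1-{8-[(tert-butyldiphenylsilyl)oxy]octyl}-4-oxo-5-[(2Z)-pent-2-en-1-yl]cyclopent-2-en-1-yl acetate F3, in which the oxygen is capped and neither pathway is open. Acid-mediated equilibration of F3 (p-toluenesulfonic acid, CHCl3, 40 °C), now between acetoxy and alkyl as the cis partners, should then give 14, and the route continues with step 8.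

Step 4. Proton transfer from the doubly activated α-CH2 of the β,γ-unsaturated aldehyde to the furyllithium may compete with addition, followed by migration of the double bond into conjugation. The fallback sets out from 6 and 5 and returns at 9. Jones oxidation of 6 (CrO3, H2SO4, acetone, 0 °C) gives (Z)-hex-3-enoic acid F4. Coupling with N,O-dimethylhydroxylamine hydrochloride (carbonyldiimidazole, CH2Cl2) gives the Weinreb amide (Z)-N-methoxy-N-methylhex-3-enamide F5. Addition of the lithiofuran 8, generated from 5 as in step 4, at −78 °C and a cold buffered quench gives the furyl ketone (3Z)-1-(5-{8-[(tert-butyldiphenylsilyl)oxy]octyl}furan-2-yl)hex-3-en-1-one F6; the chelated tetrahedral adduct protects the carbonyl until work-up. Immediate Luche reduction (NaBH4, CeCl3·7H2O, MeOH, −78 °C) then gives 9.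

**Further compounds**
F1 | step 5 | (4R,5S)-4-{8-[(tert-butyldiphenylsilyl)oxy]octyl}-4-hydroxy-5-[(2Z)-pent-2-en-1-yl]cyclopent-2-en-1-one | CC/C=C\C[C@@H]1C(=O)C=C[C@@]1(CCCCCCCCO[Si](c2ccccc2)(c2ccccc2)C(C)(C)C)O
F2 | step 5 | (4R,5R)-4-{8-[(tert-butyldiphenylsilyl)oxy]octyl}-4-hydroxy-5-[(2Z)-pent-2-en-1-yl]cyclopent-2-en-1-one | CC/C=C\C[C@H]1C(=O)C=C[C@@]1(CCCCCCCCO[Si](c2ccccc2)(c2ccccc2)C(C)(C)C)O
F3 | step 6 | (1S,5R)-1-{8-[(tert-butyldiphenylsilyl)oxy]octyl}-4-oxo-5-[(2Z)-pent-2-en-1-yl]cyclopent-2-en-1-yl acetate | CC/C=C\C[C@H]1C(=O)C=C[C@]1(CCCCCCCCO[Si](c2ccccc2)(c2ccccc2)C(C)(C)C)OC(C)=O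
F4 | step 4 | (Z)-hex-3-enoic acid | CC/C=C\CC(=O)O
F5 | step 4 | (Z)-N-methoxy-N-methylhex-3-enamide | CC/C=C\CC(=O)N(C)OC
F6 | step 4 | (3Z)-1-(5-{8-[(tert-butyldiphenylsilyl)oxy]octyl}furan-2-yl)hex-3-en-1-one | CC/C=C\CC(=O)c1ccc(CCCCCCCCO[Si](c2ccccc2)(c2ccccc2)C(C)(C)C)o1
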